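**Retrosynthetic overview**
1. Gericudranin D ⇒ its hexa-O-benzyl ether (global hydrogenolysis last) ⇒ the 6,8-dibromide of tetra-O-benzylaromadendrin plus two 4-(benzyloxy)benzylzinc chloride units (twofold Negishi benzylation at the only free positions of ring A).
2. Ring C of tetra-O-benzylaromadendrin is cut at O1–C8a and C2–C3. 4-(Benzyloxy)benzaldehyde supplies O1, C2 and ring B; the silyl enol ether of a 2-(benzyloxy)-1-(2-fluoroaryl)ethanone supplies C3, C4 and ring A. The forward step is an enantioselective aldol/SNAr annulation (formal [4+2]).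
3. Enabling feature: in ring C the array O1–C8a=C4a–C4=O is a vinylogous ester. The single C4 carbonyl makes C3 an enolate carbon and makes C8a, ortho to it on ring A, an SNAr site once C8a carries fluorine. The ring A oxygens on C5 and C7 are meta to C8a and do not deactivate it, and O1–C2 is a latent aldehyde C=O.
4. The fluoro ketone comes from 5-fluororesorcinol by benzylation, bromination next to fluorine, and Br/Li exchange with Weinreb acylation.
5. Ring order: ring A, ring B and the two outer phenol rings are bought; ring C is the only ring formed (key step).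

Key step: step 5

Assumption: the cinchonidine-derived cation is taken to deliver the (2R) series. If the sense of induction proves opposite, the pseudoenantiomeric cinchonine-derived salt is used with no other change.

Step 1
Reactants: 1 5-fluorobenzene-1,3-diol
Product: 2 1,3-bis(benzyloxy)-5-fluorobenzene
Conditions: BnBr (2.2 equiv), K2CO3, DMF, rt to 50 °C
Reagents that add atoms: benzyl bromide BrCc1ccccc1
Why: Williamson ether synthesis, in which both phenoxides are alkylated and the aryl fluoride is inert to carbonate.

Step 2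
Reactants: 2 1,3-bis(benzyloxy)-5-fluorobenzene
Product: 3 1,5-bis(benzyloxy)-2-bromo-3-fluorobenzene
Conditions: NBS (1.0 equiv), MeCN, 0 °C, dark
Reagents that add atoms: N-bromosuccinimide O=C1CCC(=O)N1Br
Why: Electrophilic aromatic bromination, which should attack the position ortho to one and para to the other benzyloxy group (next to fluorine) rather than the crowded position between the two ethers, as is usual for resorcinol diethers.

Step 3
Reactants: 3 1,5-bis(benzyloxy)-2-bromo-3-fluorobenzene; 4 2-(benzyloxy)-N-methoxy-N-methylacetamide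
Product: 6 2-(benzyloxy)-1-[2,4-bis(benzyloxy)-6-fluorophenyl]ethan-1-one, via aryllithium 5 (not isolated)
Conditions: n-BuLi (1.05 equiv), THF, −78 °C; then 4, −78 °C; aq. HCl
Reagents that add atoms: none
Why: Bromine–lithium exchange followed by Weinreb ketone synthesis, where exchange at −78 °C is faster than deprotonation or loss of LiF and the chelated tetrahedral adduct prevents over-addition.

Step 4
Reactants: 6 2-(benzyloxy)-1-[2,4-bis(benzyloxy)-6-fluorophenyl]ethan-1-one
Product: 7 (Z)-{2-(benzyloxy)-1-[2,4-bis(benzyloxy)-6-fluorophenyl]ethenyloxy}(tert-butyl)dimethylsilane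
Conditions: TBSOTf (1.3 equiv), Et3N (2 equiv), CH2Cl2, 0 °C
Reagents that add atoms: tert-butyldimethylsilyl triflate CC(C)(C)[Si](C)(C)OS(=O)(=O)C(F)(F)F
Why: Soft enolisation with O-silylation (silyl triflate/amine) of an aryl ketone, which should give the thermodynamically preferred (Z)-enol ether with the two oxygen substituents cis.

Step 5
Reactants: 7 (Z)-{2-(benzyloxy)-1-[2,4-bis(benzyloxy)-6-fluorophenyl]ethenyloxy}(tert-butyl)dimethylsilane; 8 4-(benzyloxy)benzaldehyde
Product: 11 (2R,3R)-3,5,7-tris(benzyloxy)-2-[4-(benzyloxy)phenyl]-2,3-dihydro-4H-chromen-4-one, via ammonium enolate 9 (not isolated), via anti-aldolate 10 (not isolated)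
Conditions: 8 (1.1 equiv), O-allyl-N-(9-anthracenylmethyl)cinchonidinium hydrogen difluoride (10 mol%), 4 Å molecular sieves, toluene–THF, −40 to 0 °C; pH 7 buffer
Reagents that add atoms: none
Why: Proposed new method: catalytic fluoride strips the silyl group from 7 to give the chiral ammonium (Z)-enolate 9, which adds reversibly to aldehyde 8 (C2–C3 bond), and the ammonium anti-aldolate 10 then attacks the fluorine-bearing C8a ortho to the C4 carbonyl by addition–elimination (O1–C8a bond), the expelled fluoride desilylating the next molecule of 7, so that the leaving group is the chain carrier, t-BuMe2SiF is the only by-product and no stoichiometric base is ever present. The closest known reaction types are the chiral quaternary ammonium bifluoride-catalysed Mukaiyama aldol of silyl enol ethers of α-alkoxy aryl ketones, the phase-transfer asymmetric Darzens condensation (reversible aldol, then irreversible stereo-determining ring closure of an ammonium aldolate) and the fluoride-catalysed SNAr etherification of aryl fluorides by silyl ethers; their merger into an aldol/O-arylation annulation is what is new. Ring C closes in a 6-endo-trig sense onto the C8a=C4a–C4=O vinylogous acyl fluoride, in a Meisenheimer-type addition whose negative charge rests on the C4 oxygen, and ring A rearomatises by loss of fluoride. C2 should be set by the cinchonidinium cation, which shields one face of the contact ion pair in the addition and, under Curtin–Hammett conditions, in the irreversible closure, while C3 is set relative to C2 by the half-chair closure, in which only the anti-aldolate can place the C2 aryl and the C3 benzyloxy group both pseudo-equatorial (2,3-trans), the syn-aldolate reverting by retro-aldol. The step needs closure to outrun β-elimination to the chalcone, O-silylation of 10 and enolisation with ring opening of 11: fluorine ortho to the acyl group with O5 and O7 only meta to C8a keeps the SNAr fast, the bulky t-BuMe2Si group resists transfer to the hindered alkoxide, and in 11 the C4 carbonyl is locked coplanar with a ring that carries three donor oxygens (a vinylogous carbonate), so that H3 of 11 should be less acidic than ketone 6, the conjugate acid of enolate 9, whose carbonyl is twisted out of conjugation by its two ortho substituents.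

Step 6
Reactants: 11 (2R,3R)-3,5,7-tris(benzyloxy)-2-[4-(benzyloxy)phenyl]-2,3-dihydro-4H-chromen-4-one
Product: 12 (2R,3R)-3,5,7-tris(benzyloxy)-2-[4-(benzyloxy)phenyl]-6,8-dibromo-2,3-dihydro-4H-chromen-4-one
Conditions: NBS (2.05 equiv), MeCN–CH2Cl2, 0 °C to rt, dark
Reagents that add atoms: N-bromosuccinimide O=C1CCC(=O)N1Br
Why: Electrophilic aromatic bromination, in which C6 and C8 of ring A (each ortho or para to all three ring A oxygens O1, O5 and O7) are far more nucleophilic than ring B or the benzyl groups, and the neutral medium leaves C2 and C3 untouched.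

Step 7
Reactants: 13 4-(benzyloxy)benzyl chloride
Product: 14 [4-(benzyloxy)benzyl]zinc chloride (THF solution)
Conditions: Zn dust (1.5 equiv), LiCl (1.5 equiv), THF, 25 °C; decanted from excess Zn
Reagents that add atoms: zinc [Zn]
Why: LiCl-mediated direct insertion of zinc into a benzylic chloride, a standard entry to benzylic zinc chlorides.

Step 8
Reactants: 12 (2R,3R)-3,5,7-tris(benzyloxy)-2-[4-(benzyloxy)phenyl]-6,8-dibromo-2,3-dihydro-4H-chromen-4-one; 14 [4-(benzyloxy)benzyl]zinc chloride
Product: 15 (2R,3R)-3,5,7-tris(benzyloxy)-6,8-bis[4-(benzyloxy)benzyl]-2-[4-(benzyloxy)phenyl]-2,3-dihydro-4H-chromen-4-one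
Conditions: 14 (3 equiv), Pd(OAc)2 (5 mol%), 2-dicyclohexylphosphino-2',6'-dimethoxybiphenyl (10 mol%), THF, 25–40 °C
Reagents that add atoms: none
Why: Twofold Negishi cross-coupling, in which the bulky electron-rich biaryl phosphine promotes oxidative addition of zerovalent palladium at the hindered C6–Br and C8–Br bonds and the non-basic zinc reagent spares the ketone and both stereocentres.

Step 9
Reactants: 15 (2R,3R)-3,5,7-tris(benzyloxy)-6,8-bis[4-(benzyloxy)benzyl]-2-[4-(benzyloxy)phenyl]-2,3-dihydro-4H-chromen-4-one
Product: 16 gericudranin D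
Conditions: H2 (1 atm), Pd/C, THF–MeOH, rt
Reagents that add atoms: none
Why: Catalytic hydrogenolysis of the six O-benzyl ethers under neutral conditions, standard for benzyl-protected dihydroflavonols, which should leave the diarylmethane C–C bonds, the C4 ketone and both stereocentres intact.

**Compound list**
1 | 5-fluorobenzene-1,3-diol | Oc1cc(O)cc(F)c1 | starting material
2 | 1,3-bis(benzyloxy)-5-fluorobenzene | Fc1cc(OCc2ccccc2)cc(OCc2ccccc2)c1 | intermediate
3 | 1,5-bis(benzyloxy)-2-bromo-3-fluorobenzene | Fc1cc(OCc2ccccc2)cc(OCc2ccccc2)c1Br | intermediate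
4 | 2-(benzyloxy)-N-methoxy-N-methylacetamide | CON(C)C(=O)COCc1ccccc1 | starting material
5 | [2,4-bis(benzyloxy)-6-fluorophenyl]lithium | [Li]c1c(F)cc(OCc2ccccc2)cc1OCc1ccccc1 | intermediate
6 | 2-(benzyloxy)-1-[2,4-bis(benzyloxy)-6-fluorophenyl]ethan-1-one | O=C(COCc1ccccc1)c1c(F)cc(OCc2ccccc2)cc1OCc1ccccc1 | intermediate
7 | (Z)-{2-(benzyloxy)-1-[2,4-bis(benzyloxy)-6-fluorophenyl]ethenyloxy}(tert-butyl)dimethylsilane | CC(C)(C)[Si](C)(C)O/C(=C\OCc1ccccc1)c1c(F)cc(OCc2ccccc2)cc1OCc1ccccc1 | intermediate
8 | 4-(benzyloxy)benzaldehyde | O=Cc1ccc(OCc2ccccc2)cc1 | starting material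
9 | (Z)-2-(benzyloxy)-1-[2,4-bis(benzyloxy)-6-fluorophenyl]ethen-1-olate (ion pair with the chiral ammonium cation) | [O-]/C(=C\OCc1ccccc1)c1c(F)cc(OCc2ccccc2)cc1OCc1ccccc1 | intermediate
10 | (1R,2R)-2-(benzyloxy)-3-[2,4-bis(benzyloxy)-6-fluorophenyl]-1-[4-(benzyloxy)phenyl]-3-oxopropan-1-olate (anti; ion pair with the chiral ammonium cation) | O=C(c1c(F)cc(OCc2ccccc2)cc1OCc1ccccc1)[C@H](OCc1ccccc1)[C@H]([O-])c1ccc(OCc2ccccc2)cc1 | intermediate
11 | (2R,3R)-3,5,7-tris(benzyloxy)-2-[4-(benzyloxy)phenyl]-2,3-dihydro-4H-chromen-4-one (tetra-O-benzylaromadendrin) | O=C1c2c(OCc3ccccc3)cc(OCc3ccccc3)cc2O[C@H](c2ccc(OCc3ccccc3)cc2)[C@H]1OCc1ccccc1 | intermediate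
12 | (2R,3R)-3,5,7-tris(benzyloxy)-2-[4-(benzyloxy)phenyl]-6,8-dibromo-2,3-dihydro-4H-chromen-4-one | O=C1c2c(OCc3ccccc3)c(Br)c(OCc3ccccc3)c(Br)c2O[C@H](c2ccc(OCc3ccccc3)cc2)[C@H]1OCc1ccccc1 | intermediate
13 | 4-(benzyloxy)benzyl chloride | ClCc1ccc(OCc2ccccc2)cc1 | starting material
14 | [4-(benzyloxy)benzyl]zinc chloride | Cl[Zn]Cc1ccc(OCc2ccccc2)cc1 | intermediate
15 | (2R,3R)-3,5,7-tris(benzyloxy)-6,8-bis[4-(benzyloxy)benzyl]-2-[4-(benzyloxy)phenyl]-2,3-dihydro-4H-chromen-4-one | O=C1c2c(OCc3ccccc3)c(Cc3ccc(OCc4ccccc4)cc3)c(OCc3ccccc3)c(Cc3ccc(OCc4ccccc4)cc3)c2O[C@H](c2ccc(OCc3ccccc3)cc2)[C@H]1OCc1ccccc1 | intermediate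
16 | gericudranin D, (2R,3R)-3,5,7-trihydroxy-6,8-bis(4-hydroxybenzyl)-2-(4-hydroxyphenyl)-2,3-dihydro-4H-chromen-4-one | O=C1c2c(O)c(Cc3ccc(O)cc3)c(O)c(Cc3ccc(O)cc3)c2O[C@H](c2ccc(O)cc2)[C@H]1O | target

Total step count: 9. Longest linear sequence: 8 (steps 1–6, 8 and 9).

**Steps most likely to fail**

**Step 5.**
- What may go wrong:
  - The chiral cation may discriminate poorly once retro-aldol is faster than ring closure, which would erode the enantioselectivity.
  - A slow SNAr closure would let β-elimination to the α-benzyloxychalcone take over.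
  - The anionic chain carriers may enolise the product and open its ring, which would racemise C2.
- Fallback: known chemistry in which O1 comes from a phenol instead of the aldehyde. It sets out from aldehyde 8 and comes back at 11.
  - Commercial 1-[2,4-bis(benzyloxy)-6-hydroxyphenyl]ethan-1-one is protected (MOMCl, i-Pr2NEt, CH2Cl2) as the MOM ether 1-[2,4-bis(benzyloxy)-6-(methoxymethoxy)phenyl]ethan-1-one F1.
  - Claisen–Schmidt condensation of F1 with 8 (KOH, EtOH) should give the (E)-chalcone F2.
  - Juliá–Colonna epoxidation (poly-L-leucine, urea–H2O2, DBU, THF) should give the (2R,3S)-epoxy ketone F3.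
  - HCl in MeOH removes the MOM group, and the freed phenol opens the epoxide at the benzylic carbon with inversion (6-endo). The untouched α-carbon keeps the absolute configuration, which should give the (2R,3R)-3-hydroxyflavanone F4.
  - Benzyl 2,2,2-trichloroacetimidate with catalytic TfOH converts F4 into 11.

**Step 8.**
- What may go wrong:
  - Oxidative addition at the doubly ortho-substituted, electron-rich C–Br bonds may be sluggish, leaving the second coupling incomplete.
  - Protodebromination may compete.
  - The electron-rich benzylic zinc reagent may homocouple.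
- Fallback: it sets out from 11 and comes back at 16.
  - Hydrogenolysis of 11 (H2, Pd/C, THF–MeOH) should give (2R,3R)-aromadendrin F5.
  - F5 is alkylated at C6 and C8 with 4-hydroxybenzyl alcohol under mild acid catalysis in dioxane. This is a Friedel–Crafts-type hydroxybenzylation of the phloroglucinol-type ring A through the p-quinone methide or benzylic cation.
  - The alcohol is added slowly to suppress its self-condensation.

**Step 9.**
- What may go wrong:
  - The hindered C5 and C7 ethers may cleave incompletely.
  - On prolonged exposure over-reduction may set in, by hydrogenolysis of the benzylic C2–O1 bond or reduction of the C4 ketone.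
- Fallback: it sets out from 15 and comes back at 16.
  - Non-reductive Lewis acid debenzylation with BCl3 and pentamethylbenzene as cation scavenger (CH2Cl2, −78 °C) is used.
  - No new compound arises on the way (F0).

**Further compounds**
F1 | step 5 | 1-[2,4-bis(benzyloxy)-6-(methoxymethoxy)phenyl]ethan-1-one | CC(=O)c1c(OCOC)cc(OCc2ccccc2)cc1OCc1ccccc1
F2 | step 5 | (E)-1-[2,4-bis(benzyloxy)-6-(methoxymethoxy)phenyl]-3-[4-(benzyloxy)phenyl]prop-2-en-1-one | O=C(/C=C/c1ccc(OCc2ccccc2)cc1)c1c(OCOC)cc(OCc2ccccc2)cc1OCc1ccccc1
F3 | step 5 | [2,4-bis(benzyloxy)-6-(methoxymethoxy)phenyl]{(2R,3S)-3-[4-(benzyloxy)phenyl]oxiran-2-yl}methanone | O=C(c1c(OCOC)cc(OCc2ccccc2)cc1OCc1ccccc1)[C@@H]1O[C@H]1c1ccc(OCc2ccccc2)cc1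
F4 | step 5 | (2R,3R)-5,7-bis(benzyloxy)-2-[4-(benzyloxy)phenyl]-3-hydroxy-2,3-dihydro-4H-chromen-4-one | O=C1c2c(OCc3ccccc3)cc(OCc3ccccc3)cc2O[C@H](c2ccc(OCc3ccccc3)cc2)[C@H]1O
F5 | step 8 | (2R,3R)-aromadendrin, (2R,3R)-3,5,7-trihydroxy-2-(4-hydroxyphenyl)-2,3-dihydro-4H-chromen-4-one | O=C1c2c(O)cc(O)cc2O[C@H](c2ccc(O)cc2)[C@H]1O
F0 | step 9 | none | none
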